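**Retrosynthetic overview**

1. Target 11 comes from 10 by removal of three O-benzyl groups; its only stereocentre, C4 (R), is set by enantioselective CuH conjugate reduction of the C3=C4 bond of coumarin 7, followed by reoxidation at C8.
2. Coumarin 7 comes from the 3-silylcoumarin 6 by protodesilylation at C3.
3. 6 comes from iodophenol 3, alkyne 4 (supplying C4 and C3) and CO 5 (supplying C2): one palladium-catalysed operation forms C4a–C4, C3–C2 and C2–O1 and closes the pyranone ring, the only ring built; rings A and B and the C8 acyl chain arrive with phloretin 1.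
4. Feature used: O1 and C4 of the pyranone ring sit on the neighbouring ring-A carbons C8a and C4a, and C8a lies beside the acyl-bearing C8. Leaving only the C8a oxygen free and placing iodine on C4a therefore fixes the 8-acyl (not 6-acyl) constitution.
5. 3 comes from ortho-iodination of 2, which comes from selective tribenzylation of 1.

Key step: step 3

Assumption: with (R)-DTBM-SEGPHOS the hydride is taken to add to the Si face of C4 (giving 4R), by analogy with 4-arylcoumarins lacking a C5 substituent; if the first run shows the opposite sense, the (S) ligand is used and nothing else changes.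

**Route**

Step 1
Reactants: 1 phloretin
Product: 2 1-[2,4-bis(benzyloxy)-6-hydroxyphenyl]-3-[4-(benzyloxy)phenyl]propan-1-one
Conditions: BnBr (3.1 equiv), K2CO3 (3.3 equiv), DMF, rt to 50 °C
Reagents that add atoms: benzyl bromide, BrCc1ccccc1
Why: Williamson etherification should take the para hydroxyl of ring A, the ring B hydroxyl and one of the two equivalent ortho hydroxyls, while the last ortho hydroxyl, locked in a six-membered hydrogen bond to the ketone, is the least nucleophilic and stays free.

Step 2
Reactants: 2 1-[2,4-bis(benzyloxy)-6-hydroxyphenyl]-3-[4-(benzyloxy)phenyl]propan-1-one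
Product: 3 1-[4,6-bis(benzyloxy)-2-hydroxy-3-iodophenyl]-3-[4-(benzyloxy)phenyl]propan-1-one
Conditions: NIS (1.05 equiv), TsOH·H2O (cat.), MeCN/CH2Cl2, 0 °C, dark
Reagents that add atoms: N-iodosuccinimide, O=C1CCC(=O)N1I
Why: Electrophilic aromatic iodination should occur on the trioxygenated ring A rather than ring B, at the carbon between the free hydroxyl and a benzyloxy group rather than the more crowded carbon between two benzyloxy groups, as is usual for 2-hydroxy-4,6-dialkoxyaryl ketones.

Step 3
Reactants: 3 1-[4,6-bis(benzyloxy)-2-hydroxy-3-iodophenyl]-3-[4-(benzyloxy)phenyl]propan-1-one; 4 1-phenyl-2-(trimethylsilyl)acetylene; 5 carbon monoxide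
Product: 6 5,7-bis(benzyloxy)-8-{3-[4-(benzyloxy)phenyl]propanoyl}-4-phenyl-3-(trimethylsilyl)-2H-chromen-2-one
Conditions: Pd(OAc)2 (5 mol %), pyridine (2 equiv), Bu4NCl (1 equiv), 4 (5 equiv), CO (1 atm), DMF, 120 °C
Reagents that add atoms: none
Why: Pd(OAc)2 is reduced in the flask to zerovalent palladium, which inserts into the C–I bond of 3; the arylpalladium iodide adds syn across alkyne 4 before it takes up CO, CO then inserts into the vinyl–palladium bond, and the neighbouring phenoxide (freed by pyridine) attacks the acylpalladium to form C2–O1 and release zerovalent palladium. The closest known reaction is the palladium-catalysed carbonylative annulation of o-iodophenols with internal alkynes, silylalkynes included, to 3,4-disubstituted coumarins. The one ring closed is the pyranone ring, by lactonisation of the phenol oxygen onto the acyl carbon (6-exo-trig attack, or equally C–O reductive elimination from a seven-membered oxapalladacycle). No stereocentre is formed. Two selectivities are needed: alkyne insertion before CO insertion, favoured by one atmosphere of CO, excess alkyne, high temperature and the small pyridine ligand, and delivery of the aryl group to the phenyl-bearing alkyne carbon, secured by the bulky trimethylsilyl group taking the position next to palladium and away from the doubly ortho-substituted aryl group. The constitution of ring A needs no selectivity, since only the C8a oxygen is free and iodine sits on C4a.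

Step 4
Reactants: 6 5,7-bis(benzyloxy)-8-{3-[4-(benzyloxy)phenyl]propanoyl}-4-phenyl-3-(trimethylsilyl)-2H-chromen-2-one
Product: 7 5,7-bis(benzyloxy)-8-{3-[4-(benzyloxy)phenyl]propanoyl}-4-phenyl-2H-chromen-2-one
Conditions: Bu4NF·3H2O (1.5 equiv), THF, 0 °C to rt
Reagents that add atoms: none
Why: Fluoride-induced protodesilylation of a vinylsilane should be easy here because silicon sits alpha to the lactone carbonyl, so attack of fluoride at silicon releases a carbonyl-stabilised C3 carbanion equivalent that water protonates.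

Step 5
Reactants: 7 5,7-bis(benzyloxy)-8-{3-[4-(benzyloxy)phenyl]propanoyl}-4-phenyl-2H-chromen-2-one
Product: 9 (4R)-5,7-bis(benzyloxy)-8-{3-[4-(benzyloxy)phenyl]-1-hydroxypropyl}-4-phenyl-3,4-dihydro-2H-chromen-2-one (both carbinol epimers), via bis-silylated ketene acetal 8 (not isolated)
Conditions: Cu(OAc)2·H2O (5 mol %), (R)-DTBM-SEGPHOS (5.5 mol %), (EtO)2MeSiH (4 equiv), toluene, 0 °C to rt; then H2O/THF, NH4F (cat.), 0 °C
Reagents that add atoms: none
Why: In this asymmetric conjugate (1,4) reduction, bisphosphine-ligated CuH formed from Cu(OAc)2 and the silane delivers hydride to the Si face of C4 (C4a > phenyl > C3) under ligand control to set the (4R) centre, and the copper enolate is trapped by the silane as a silyl ketene acetal that resists further reduction; since the same catalyst hydrosilylates aryl ketones, the C8 ketone is deliberately driven to its silyl ether (a temporary, uncontrolled carbinol centre), and any ketone that survives is already 10 and passes unchanged through step 6.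

Step 6
Reactants: 9 (4R)-5,7-bis(benzyloxy)-8-{3-[4-(benzyloxy)phenyl]-1-hydroxypropyl}-4-phenyl-3,4-dihydro-2H-chromen-2-one
Product: 10 (4R)-5,7-bis(benzyloxy)-8-{3-[4-(benzyloxy)phenyl]propanoyl}-4-phenyl-3,4-dihydro-2H-chromen-2-one
Conditions: Dess–Martin periodinane (1.5 equiv), NaHCO3, CH2Cl2, 0 °C to rt
Reagents that add atoms: none
Why: Buffered Dess–Martin oxidation should return the benzylic carbinol to the aryl ketone (and any lactol from over-reduction to the lactone) without touching the benzyl ethers or the C4 centre, which has no adjacent carbonyl and cannot epimerise.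

Step 7
Reactants: 10 (4R)-5,7-bis(benzyloxy)-8-{3-[4-(benzyloxy)phenyl]propanoyl}-4-phenyl-3,4-dihydro-2H-chromen-2-one
Product: 11 (4R)-5,7-dihydroxy-8-[3-(4-hydroxyphenyl)propanoyl]-4-phenyl-3,4-dihydro-2H-chromen-2-one
Conditions: H2 (1 atm), 10% Pd/C, EtOAc/THF, rt
Reagents that add atoms: none
Why: Catalytic hydrogenolysis should cleave the three aryl benzyl ethers while the chelated, electron-rich aryl ketone and the C4 centre (no heteroatom on carbon) are left alone, and the aprotic solvent avoids solvolytic opening of the aryl lactone that could let it re-close onto the C5 hydroxyl.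

**Compound list**

1 | phloretin | O=C(CCc1ccc(O)cc1)c1c(O)cc(O)cc1O | starting material
2 | 1-[2,4-bis(benzyloxy)-6-hydroxyphenyl]-3-[4-(benzyloxy)phenyl]propan-1-one | O=C(CCc1ccc(OCc2ccccc2)cc1)c1c(O)cc(OCc2ccccc2)cc1OCc1ccccc1 | intermediate
3 | 1-[4,6-bis(benzyloxy)-2-hydroxy-3-iodophenyl]-3-[4-(benzyloxy)phenyl]propan-1-one | O=C(CCc1ccc(OCc2ccccc2)cc1)c1c(O)c(I)c(OCc2ccccc2)cc1OCc1ccccc1 | intermediate
4 | 1-phenyl-2-(trimethylsilyl)acetylene | C[Si](C)(C)C#Cc1ccccc1 | starting material
5 | carbon monoxide | [C-]#[O+] | starting material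
6 | 5,7-bis(benzyloxy)-8-{3-[4-(benzyloxy)phenyl]propanoyl}-4-phenyl-3-(trimethylsilyl)-2H-chromen-2-one | O=C1Oc2c(C(=O)CCc3ccc(OCc4ccccc4)cc3)c(OCc3ccccc3)cc(OCc3ccccc3)c2C(c2ccccc2)=C1[Si](C)(C)C | intermediate
7 | 5,7-bis(benzyloxy)-8-{3-[4-(benzyloxy)phenyl]propanoyl}-4-phenyl-2H-chromen-2-one | O=C1Oc2c(C(=O)CCc3ccc(OCc4ccccc4)cc3)c(OCc3ccccc3)cc(OCc3ccccc3)c2C(c2ccccc2)=C1 | intermediate
8 | (4R)-5,7-bis(benzyloxy)-2-[diethoxy(methyl)silyloxy]-8-{3-[4-(benzyloxy)phenyl]-1-[diethoxy(methyl)silyloxy]propyl}-4-phenyl-4H-chromene (side-chain carbinol carbon unassigned; not isolated) | CCO[Si](C)(OCC)OC1=C[C@H](c2ccccc2)c2c(OCc3ccccc3)cc(OCc3ccccc3)c(C(O[Si](C)(OCC)OCC)CCc3ccc(OCc4ccccc4)cc3)c2O1 | intermediate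
9 | (4R)-5,7-bis(benzyloxy)-8-{3-[4-(benzyloxy)phenyl]-1-hydroxypropyl}-4-phenyl-3,4-dihydro-2H-chromen-2-one (both carbinol epimers) | O=C1C[C@H](c2ccccc2)c2c(OCc3ccccc3)cc(OCc3ccccc3)c(C(O)CCc3ccc(OCc4ccccc4)cc3)c2O1 | intermediate
10 | (4R)-5,7-bis(benzyloxy)-8-{3-[4-(benzyloxy)phenyl]propanoyl}-4-phenyl-3,4-dihydro-2H-chromen-2-one | O=C1C[C@H](c2ccccc2)c2c(OCc3ccccc3)cc(OCc3ccccc3)c(C(=O)CCc3ccc(OCc4ccccc4)cc3)c2O1 | intermediate
11 | (4R)-5,7-dihydroxy-8-[3-(4-hydroxyphenyl)propanoyl]-4-phenyl-3,4-dihydro-2H-chromen-2-one | O=C1C[C@H](c2ccccc2)c2c(O)cc(O)c(C(=O)CCc3ccc(O)cc3)c2O1 | target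

**Step count and risks**

Total step count: 7. Longest linear sequence: 7 steps (1 to 11).

Steps most likely to fail:

Step 3. The arylpalladium formed from 3 is flanked by a phenoxide and a benzyloxy group, so carbopalladation of the bulky silylalkyne may be slow. CO may then insert first (aroylpalladium, leading to aryl esters), the iodide may be reduced off, or the regiochemistry of alkyne insertion may erode. Early loss of the silyl group would be harmless, since it leads to 7. The fallback uses neither CO nor silicon and sets out from 3. A Heck reaction with ethyl acrylate (Pd(OAc)2, tri(o-tolyl)phosphine, Et3N, DMF, 100 °C) should give ethyl (2E)-3-{4,6-bis(benzyloxy)-3-[3-(4-benzyloxyphenyl)propanoyl]-2-hydroxyphenyl}prop-2-enoate F1. A second Heck arylation of F1 with iodobenzene (Pd(OAc)2, Bu4NOAc/Bu4NBr melt, 100 °C) places the phenyl group trans to the ester and gives ethyl (2Z)-3-{4,6-bis(benzyloxy)-3-[3-(4-benzyloxyphenyl)propanoyl]-2-hydroxyphenyl}-3-phenylprop-2-enoate F2. Its phenol is cis to the ester and should lactonise in the flask with loss of ethanol, so the fallback rejoins the route at 7 and replaces steps 3 and 4.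

Step 5. Hydride transfer to C4 may be slow, because this carbon carries two aryl groups, is crowded by the C5 benzyloxy group and is made less electrophilic by the C5 and C7 oxygens; facial discrimination may then be poor, and hydride may go instead to the lactone carbonyl. The fallback sets out from 7 and avoids hydride reagents. Aqueous NaOH in THF should open the lactone to disodium (2Z)-3-{4,6-bis(benzyloxy)-3-[3-(4-benzyloxyphenyl)propanoyl]-2-oxidophenyl}-3-phenylprop-2-enoate F3. Homogeneous asymmetric hydrogenation of this salt ([Rh(cod)2]BF4 with the Chiraphos enantiomer that gives the R centre, H2 under pressure, MeOH) should reduce only the C=C bond, leaving ketone and benzyl ethers, to give disodium (3R)-3-{4,6-bis(benzyloxy)-3-[3-(4-benzyloxyphenyl)propanoyl]-2-oxidophenyl}-3-phenylpropanoate F4. Acidification with HCl relactonises onto the only free phenol, so the fallback rejoins the route at 10 and replaces steps 5 and 6.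

Step 1. Discrimination among the four hydroxyls may be incomplete, giving mixtures of di-, tri- and tetra-ethers. The fallback sets out from 1 and separates protection from selection. Exhaustive benzylation (excess BnBr, K2CO3, DMF, 80 °C) should give 3-[4-(benzyloxy)phenyl]-1-[2,4,6-tris(benzyloxy)phenyl]propan-1-one F5. Chelation-controlled cleavage of one of the two equivalent benzyl ethers ortho to the ketone (MgBr2·OEt2, toluene/Et2O, reflux) should then return the route to 2.

**Further compounds**

F1 | step 3 | ethyl (2E)-3-{4,6-bis(benzyloxy)-3-[3-(4-benzyloxyphenyl)propanoyl]-2-hydroxyphenyl}prop-2-enoate | CCOC(=O)/C=C/c1c(O)c(C(=O)CCc2ccc(OCc3ccccc3)cc2)c(OCc2ccccc2)cc1OCc1ccccc1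
F2 | step 3 | ethyl (2Z)-3-{4,6-bis(benzyloxy)-3-[3-(4-benzyloxyphenyl)propanoyl]-2-hydroxyphenyl}-3-phenylprop-2-enoate | CCOC(=O)/C=C(/c1ccccc1)c1c(O)c(C(=O)CCc2ccc(OCc3ccccc3)cc2)c(OCc2ccccc2)cc1OCc1ccccc1
F3 | step 5 | disodium (2Z)-3-{4,6-bis(benzyloxy)-3-[3-(4-benzyloxyphenyl)propanoyl]-2-oxidophenyl}-3-phenylprop-2-enoate | [Na+].[Na+].[O-]C(=O)/C=C(/c1ccccc1)c1c([O-])c(C(=O)CCc2ccc(OCc3ccccc3)cc2)c(OCc2ccccc2)cc1OCc1ccccc1
F4 | step 5 | disodium (3R)-3-{4,6-bis(benzyloxy)-3-[3-(4-benzyloxyphenyl)propanoyl]-2-oxidophenyl}-3-phenylpropanoate | [Na+].[Na+].[O-]C(=O)C[C@H](c1ccccc1)c1c([O-])c(C(=O)CCc2ccc(OCc3ccccc3)cc2)c(OCc2ccccc2)cc1OCc1ccccc1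
F5 | step 1 | 3-[4-(benzyloxy)phenyl]-1-[2,4,6-tris(benzyloxy)phenyl]propan-1-one | O=C(CCc1ccc(OCc2ccccc2)cc1)c1c(OCc2ccccc2)cc(OCc2ccccc2)cc1OCc1ccccc1
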